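A ratio of two times orders these flasks: the 50 min during which the Ly is kept from reacting at full strength, against the half-life of the Ly charge at −20 °C.

| flask | Ly | Qo | temperature | remark | time |
|---|---|---|---|---|---|
| ash | 0.038 M | 0.19 M | −20 °C | run made earlier |  |
| birch | 0.057 M | 0.19 M | −20 °C | run made earlier |  |
| summer | 0.038 M (fed, over 50 min) | 0.190 M |  | the addition at −60 °C, then warmed to −20 °C; the feed brings no volume worth counting | 80 min |
| dusk | 0.038 M | 0.190 M | −20 °C | everything together at the start | 80 min |
| spring | 0.038 M (fed, over 50 min) | 0.190 M | −20 °C | all else is in the flask from the start; the feed brings no volume worth counting | 80 min |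
| winter | 0.038 M | 0.190 M |  | everything together at the start at −60 °C, warmed to −20 °C at 50 min | 80 min |

| run | time / min | Ly.Qo / % |
|---|---|---|
| ash | 15.0 | 32.5 |
| ash | 30.0 | 49.5 |
| ash | 50.0 | 61.8 |
| ash | 60.0 | 65.5 |
| ash | 80.0 | 72.2 |
| birch | 1.33 | 7.4 |
| birch | 2.50 | 11.0 |
| birch | 5.00 | 20.1 |
| birch | 8.00 | 29.1 |
| birch | 15.0 | 42.4 |

(standard deviation of a reading: 0.5 percentage points)

* the flask that comes out highest in amount of Ly.Qo, in percent of the Ly charged, or "all alike" when all lie within 1.5 percentage points (summer / dusk / spring / winter / all alike)
* Ly.Qo at the end, in percent of the Ly charged, summer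
* Ly.Qo at the end, in percent of the Ly charged, dusk
* Ly.Qo at the end, in percent of the Ly charged, spring
* Ly.Qo at the end, in percent of the Ly charged, winter

- the analysis behind the earlier runs scatters by 0.5 percentage points, standard deviation
- the earlier runs do not show what temperature does; that part of a forecast is a guess

Let x be the Ly.Qo reading as a fraction of the Ly charged. In the ash run, x/(1−x) stands at 0.980 after 30.0 min and at 2.60 after 80.0 min, nearly in proportion to time. That is a pseudo-second-order course in Ly, with Qo in excess. The time τ at which x/(1−x) reaches one, read from the last point as 30.8 min, is the half-life of the charge, and a batch then follows x = t/(t+τ). This half-life should shrink as the charge grows, so the birch charge gets 20.5 min. That reckons 42.3% at 15.0 min, and the reading is 42.4%.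

My own reckoning takes the two ends. Dusk repeats the ash recipe, so its clock runs from the start and gives 72.2%. A charge that waits through the delay keeps 30.0 min of reaction and gives 49.3%. Summer and winter stand near that end if little Ly reacts while they are held at −60 °C, which is a guess, since the runs do not show temperature. Spring lies between the ends, and its ratio is 1.62, so its feed outlasts a half-life.

The forecast names dusk, with 72% there, 59.3% for spring, 50% for summer and 51% for winter. Its ground for spring is that “slow feeding keeps Ly dilute, which penalises a second-order reaction”.

    Ly + Qo → Ly.Qo, rate k1*[Ly]^2*[Qo] (k = 4.79 M⁻² min⁻¹, Ea = 47.0 kJ mol⁻¹)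
    (constants at −20 °C)

Dusk comes out highest at 71.3%, with spring at 59.0%, winter at 49.9% and summer at 49.5%. At 50.0 min summer still holds 99.1% of its Ly unreacted, and its warm stretch is 0.974 half-lives. The rate carries c(Qo) as a factor, so τ scales inversely with it. The neighbour of summer charged with 0.47 M of Qo gets 12.5 min, which reckons 70.7%, and that flask gives 71.3%.

The earlier runs and the new flask come from a simulation from invented constants; the scatter is artificial.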